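**Strategy.** Everything rests on opening ring C at three bonds, C4a–C4, C4–C3 and O1–C2. Ring C is a ketone carbon (C4) on C4a, an ether oxygen (O1) on the neighbouring C8a of ring A, and a two-carbon bridge C3–C2 that carries ring B. C4 is supplied as carbon monoxide, C3–C2 as the acetylene of a ring B arylacetylene, and C4a/O1 as the C–I and OH of an ortho-iodophenol. One palladium-catalysed carbonylative alkynylation–cyclisation makes all three bonds and the flavone. The precursor is 2-iodo-3,5-bis(MOM-oxy)-4-prenylphenol, whose prenyl position (C6) is locked by symmetry. Asymmetric hydride addition to C2 (S) and acid deprotection finish the route.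

Key step: step 8

Assumption (chemistry): 3-bromo-4,5-dihydroxybenzaldehyde, tributyl(prenyl)stannane and the Ohira–Bestmann reagent are bought. Which ligand enantiomer gives the (2S) product in step 9 must be established by experiment; the (S) ligand is written as the working choice and its antipode is used if the opposite sense is found.

**Route**

Step 1
Reactants: 1 resorcinol
Product: 2 1,3-bis(methoxymethoxy)benzene
Conditions: MOMCl (2.5 equiv), i-Pr2NEt, CH2Cl2, 0 °C→rt
Reagents that add atoms: chloromethyl methyl ether, COCCl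
Why: Plain O-alkylation of both phenols to the MOM ethers, with the amine taking up HCl and no competing site in the molecule.

Step 2
Reactants: 2 1,3-bis(methoxymethoxy)benzene; 3 prenyl bromide
Product: 5 1,3-bis(methoxymethoxy)-2-(3-methylbut-2-en-1-yl)benzene, via aryllithium 4 (not isolated)
Conditions: n-BuLi (1.1 equiv), THF, 0 °C→rt; then CuBr·SMe2 (10 mol %), 3, −78 °C→rt
Reagents that add atoms: prenyl bromide (3), CC(C)=CCBr
Why: Directed ortho-metalation removes the C2–H flanked and chelated by both MOM ethers, and copper-catalysed SN2 coupling of the aryllithium with the primary allylic bromide should give the linear prenyl arene.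

Step 3
Reactants: 5 1,3-bis(methoxymethoxy)-2-(3-methylbut-2-en-1-yl)benzene
Product: 7 3,5-bis(methoxymethoxy)-4-(3-methylbut-2-en-1-yl)phenol, via aryl pinacolboronate 6 (not isolated)
Conditions: [Ir(OMe)(cod)]2 (1.5 mol %), 4,4′-di-tert-butyl-2,2′-bipyridine (3 mol %), B2pin2 (0.8 equiv), THF, 60 °C; then aq. NaOH, 30% H2O2, THF, 0 °C
Reagents that add atoms: hydrogen peroxide, OO
Why: Sterically governed iridium-catalysed aromatic C–H borylation should take the only ring C–H with no ortho substituent (para to the prenyl group), and alkaline peroxide oxidation of the C–B bond (aryl shift from boron to oxygen) then gives the phenol without touching the trisubstituted alkene or the MOM ethers.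

Step 4
Reactants: 7 3,5-bis(methoxymethoxy)-4-(3-methylbut-2-en-1-yl)phenol
Product: 8 2-iodo-3,5-bis(methoxymethoxy)-4-(3-methylbut-2-en-1-yl)phenol
Conditions: I2 (1.0 equiv), NaHCO3, THF/H2O, 0 °C, dark
Reagents that add atoms: iodine, II
Why: Electrophilic aromatic iodination of the phenoxide, in which the two positions ortho to OH are related by the twofold axis through C1 and C4 so that one equivalent of iodine can give only one mono-iodide, and ring attack on the phenoxide is faster than attack on the prenyl alkene.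

Step 5
Reactants: 9 3-bromo-4,5-dihydroxybenzaldehyde
Product: 10 3-bromo-4,5-bis(methoxymethoxy)benzaldehyde
Conditions: MOMCl (3 equiv), i-Pr2NEt, CH2Cl2, 0 °C→rt
Reagents that add atoms: chloromethyl methyl ether, COCCl
Why: MOM ether formation on both catechol hydroxyls, with the aldehyde and the aryl bromide inert to the mild base.

Step 6
Reactants: 10 3-bromo-4,5-bis(methoxymethoxy)benzaldehyde; 11 tributyl(3-methylbut-2-en-1-yl)stannane
Product: 12 3,4-bis(methoxymethoxy)-5-(3-methylbut-2-en-1-yl)benzaldehyde
Conditions: Pd(PPh3)4 (5 mol %), DMF, 100 °C; aq. KF work-up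
Reagents that add atoms: tributyl(3-methylbut-2-en-1-yl)stannane (11), CCCC[Sn](CCCC)(CCCC)CC=C(C)C
Why: Stille coupling, in which oxidative addition at C–Br, allyl transfer from tin and reductive elimination at the unsubstituted allyl terminus should give the linear prenyl arene under neutral conditions that spare the aldehyde and the MOM ethers.

Step 7
Reactants: 12 3,4-bis(methoxymethoxy)-5-(3-methylbut-2-en-1-yl)benzaldehyde; 13 dimethyl (1-diazo-2-oxopropyl)phosphonate (Ohira–Bestmann reagent)
Product: 14 5-ethynyl-1,2-bis(methoxymethoxy)-3-(3-methylbut-2-en-1-yl)benzene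
Conditions: K2CO3 (2 equiv), MeOH, 0 °C→rt
Reagents that add atoms: dimethyl (1-diazo-2-oxopropyl)phosphonate (13), CC(=O)C(=[N+]=[N-])P(=O)(OC)OC
Why: Seyferth–Gilbert homologation in its Ohira–Bestmann form, in which methoxide unmasks the diazomethylphosphonate anion, this olefinates the aldehyde, and loss of N2 with a 1,2-hydrogen shift gives the terminal alkyne under base mild enough for all other groups.

Step 8
Reactants: 8 2-iodo-3,5-bis(methoxymethoxy)-4-(3-methylbut-2-en-1-yl)phenol; 14 5-ethynyl-1,2-bis(methoxymethoxy)-3-(3-methylbut-2-en-1-yl)benzene (1.3 equiv); 15 carbon monoxide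
Product: 18 5,7-bis(methoxymethoxy)-2-[3,4-bis(methoxymethoxy)-5-(3-methylbut-2-en-1-yl)phenyl]-6-(3-methylbut-2-en-1-yl)-4H-chromen-4-one, via hydroxyaryl ynone 16 (not isolated), via diethylamino enone 17 (not isolated)
Conditions: PdCl2(dppf) (5 mol %), CO (20 bar), Et2NH, 120 °C, autoclave
Reagents that add atoms: carbon monoxide (15), [C-]#[O+]
Why: PdCl2(dppf) is reduced in the amine to zerovalent palladium, which inserts into the C–I bond of 8; CO insertion gives the aroyl complex of divalent palladium, and amine-assisted transfer of the acetylide of 14 with reductive elimination forms C4a–C4 and C4–C3 in ynone 16. Diethylamine then adds to the ynone at the carbon bearing ring B to give enaminone 17, and the ortho phenol oxygen attacks that same carbon and expels the amine, forming O1–C2. The closest known reaction type is the palladium-catalysed carbonylative coupling of 2-iodophenols with terminal arylacetylenes in a secondary amine, which gives flavones directly. Ring C closes by a 6-endo-trig addition–elimination on the enaminone (formally 6-endo-dig on the ynone), and no stereocentre is formed. The step needs carbonylation to beat direct alkynylation (which would end in a benzofuran) and amide formation, and six-ring closure to beat 5-exo closure to the aurone; fast CO insertion into the electron-rich aryl–palladium bond under CO pressure, and the enaminone, which makes the ring B carbon the electrophile, should secure this. Regiochemistry is fixed by the substrate, since the only free hydroxyl of 8 sits next to the iodide and both other oxygens are MOM ethers, so the prenyl group can only end at C6.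

Step 9
Reactants: 18 tetra-MOM flavone
Product: 20 (2S)-5,7-bis(methoxymethoxy)-2-[3,4-bis(methoxymethoxy)-5-(3-methylbut-2-en-1-yl)phenyl]-6-(3-methylbut-2-en-1-yl)-2,3-dihydro-4H-chromen-4-one, via silyl enol ether 19 (not isolated)
Conditions: Cu(OAc)2 (5 mol %), (S)-DTBM-SEGPHOS (5.5 mol %), (EtO)2MeSiH (3 equiv), toluene, 0 °C→rt; then 1 M aq. HCl/THF, 0 °C, short
Reagents that add atoms: none
Why: Copper hydride-catalysed asymmetric 1,4-reduction of a 2-substituted chromone, in which the bisphosphine-ligated hydride of monovalent copper delivers hydrogen to C2 from the face chosen by the chiral ligand (this sets the C2 stereocentre), the enolate is trapped by the silane as silyl enol ether 19 (which blocks over-reduction and opening of ring C), and brief dilute acid releases the ketone while isolated alkenes and MOM ethers stay untouched.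

Step 10
Reactants: 20 (2S)-tetra-MOM flavanone
Product: 21 (2S)-2-[3,4-dihydroxy-5-(3-methylbut-2-en-1-yl)phenyl]-5,7-dihydroxy-6-(3-methylbut-2-en-1-yl)-2,3-dihydro-4H-chromen-4-one (target)
Conditions: 2 M aq. HCl/MeOH (1:4), 40 °C, argon
Reagents that add atoms: none
Why: Acid-catalysed acetal exchange of the four aryl MOM ethers with methanol, run dilute and warm (not hot) so that the prenyl groups are not cyclised onto the neighbouring phenols and, in the absence of base, C2 is not epimerised through ring opening.

**Compound list**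

1 | resorcinol | Oc1cccc(O)c1 | starting material
2 | 1,3-bis(methoxymethoxy)benzene | COCOc1cccc(OCOC)c1 | intermediate
3 | prenyl bromide (1-bromo-3-methylbut-2-ene) | CC(C)=CCBr | starting material
4 | 2,6-bis(methoxymethoxy)phenyllithium | [Li]c1c(OCOC)cccc1OCOC | intermediate
5 | 1,3-bis(methoxymethoxy)-2-(3-methylbut-2-en-1-yl)benzene | COCOc1cccc(OCOC)c1CC=C(C)C | intermediate
6 | 2-[3,5-bis(methoxymethoxy)-4-(3-methylbut-2-en-1-yl)phenyl]-4,4,5,5-tetramethyl-1,3,2-dioxaborolane | COCOc1cc(B2OC(C)(C)C(C)(C)O2)cc(OCOC)c1CC=C(C)C | intermediate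
7 | 3,5-bis(methoxymethoxy)-4-(3-methylbut-2-en-1-yl)phenol | COCOc1cc(O)cc(OCOC)c1CC=C(C)C | intermediate
8 | 2-iodo-3,5-bis(methoxymethoxy)-4-(3-methylbut-2-en-1-yl)phenol | COCOc1cc(O)c(I)c(OCOC)c1CC=C(C)C | intermediate
9 | 3-bromo-4,5-dihydroxybenzaldehyde | O=Cc1cc(O)c(O)c(Br)c1 | starting material
10 | 3-bromo-4,5-bis(methoxymethoxy)benzaldehyde | O=Cc1cc(OCOC)c(OCOC)c(Br)c1 | intermediate
11 | tributyl(3-methylbut-2-en-1-yl)stannane | CCCC[Sn](CCCC)(CCCC)CC=C(C)C | starting material
12 | 3,4-bis(methoxymethoxy)-5-(3-methylbut-2-en-1-yl)benzaldehyde | O=Cc1cc(OCOC)c(OCOC)c(CC=C(C)C)c1 | intermediate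
13 | dimethyl (1-diazo-2-oxopropyl)phosphonate | CC(=O)C(=[N+]=[N-])P(=O)(OC)OC | starting material
14 | 5-ethynyl-1,2-bis(methoxymethoxy)-3-(3-methylbut-2-en-1-yl)benzene | C#Cc1cc(OCOC)c(OCOC)c(CC=C(C)C)c1 | intermediate
15 | carbon monoxide | [C-]#[O+] | starting material
16 | 1-[6-hydroxy-2,4-bis(methoxymethoxy)-3-(3-methylbut-2-en-1-yl)phenyl]-3-[3,4-bis(methoxymethoxy)-5-(3-methylbut-2-en-1-yl)phenyl]prop-2-yn-1-one | O=C(C#Cc1cc(OCOC)c(OCOC)c(CC=C(C)C)c1)c1c(O)cc(OCOC)c(CC=C(C)C)c1OCOC | intermediate
17 | 3-(diethylamino)-1-[6-hydroxy-2,4-bis(methoxymethoxy)-3-(3-methylbut-2-en-1-yl)phenyl]-3-[3,4-bis(methoxymethoxy)-5-(3-methylbut-2-en-1-yl)phenyl]prop-2-en-1-one (alkene geometry not fixed, isomers interconvert) | CCN(CC)C(=CC(=O)c1c(O)cc(OCOC)c(CC=C(C)C)c1OCOC)c1cc(OCOC)c(OCOC)c(CC=C(C)C)c1 | intermediate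
18 | 5,7-bis(methoxymethoxy)-2-[3,4-bis(methoxymethoxy)-5-(3-methylbut-2-en-1-yl)phenyl]-6-(3-methylbut-2-en-1-yl)-4H-chromen-4-one | O=c1cc(-c2cc(OCOC)c(OCOC)c(CC=C(C)C)c2)oc2cc(OCOC)c(CC=C(C)C)c(OCOC)c12 | intermediate
19 | (2S)-4-[diethoxy(methyl)silyloxy]-5,7-bis(methoxymethoxy)-2-[3,4-bis(methoxymethoxy)-5-(3-methylbut-2-en-1-yl)phenyl]-6-(3-methylbut-2-en-1-yl)-2H-chromene | CC(C)=CCc1cc([C@@H]2C=C(O[Si](C)(OCC)OCC)c3c(cc(OCOC)c(CC=C(C)C)c3OCOC)O2)cc(OCOC)c1OCOC | intermediate
20 | (2S)-5,7-bis(methoxymethoxy)-2-[3,4-bis(methoxymethoxy)-5-(3-methylbut-2-en-1-yl)phenyl]-6-(3-methylbut-2-en-1-yl)-2,3-dihydro-4H-chromen-4-one | CC(C)=CCc1cc([C@@H]2CC(=O)c3c(cc(OCOC)c(CC=C(C)C)c3OCOC)O2)cc(OCOC)c1OCOC | intermediate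
21 | (2S)-2-[3,4-dihydroxy-5-(3-methylbut-2-en-1-yl)phenyl]-5,7-dihydroxy-6-(3-methylbut-2-en-1-yl)-2,3-dihydro-4H-chromen-4-one | CC(C)=CCc1cc([C@@H]2CC(=O)c3c(cc(O)c(CC=C(C)C)c3O)O2)cc(O)c1O | target

**Step count.** Total: 10 steps. Longest linear sequence: 7 steps (steps 1–4, 8, 9, 10); the ring B branch (steps 5–7) joins at step 8.

**Steps most likely to fail and fallbacks**

Step 9. The hydride transfer may discriminate the faces of C2 poorly, the hindered electron-rich vinylogous ester may accept hydride slowly, or the copper enolate may open ring C by expelling the aryloxide before it is silylated. The fallback sets out from flavone 18 and comes back at 20. An achiral, more reactive copper hydride (Cu(OAc)2, 1,2-bis(diphenylphosphino)benzene, (EtO)2MeSiH, toluene) should give the racemic silyl enol ether F1, and dilute acid then gives the racemic tetra-MOM flavanone F2. F2 is resolved kinetically by asymmetric transfer hydrogenation (RhCl[(R,R)-TsDPEN]Cp*, HCO2H/Et3N, EtOAc, rt). By the usual aryl ketone model this catalyst should reduce the (2R)-ketone to the cis-(2R,4R)-flavan-4-ol F3 and leave the (2S)-ketone 20, which is separated by chromatography.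

Step 8. CO uptake may be lost so that direct alkynylation and five-membered closure take over, the amine may capture the aroylpalladium species, or oxidative addition at the doubly ortho-substituted, electron-rich C–I bond may be slow. The fallback sets out from phenol 7 (with alkyne 14) and comes back at flavone 18 by way of ynone 16, without palladium or CO. Magnesium-mediated ortho-formylation of 7 (MgCl2, Et3N, paraformaldehyde, MeCN, reflux) should give 6-hydroxy-2,4-bis(methoxymethoxy)-3-prenylbenzaldehyde F4. Its phenol is deprotonated with LiN(SiMe3)2 and the lithium acetylide of 14 (n-BuLi, THF, −78 °C) is added to give the racemic propargylic alcohol F5. MnO2 in CH2Cl2 oxidises F5 to ynone 16, which is now isolated. Warming 16 with Et2NH in EtOH closes ring C by the same amine-mediated 6-endo pathway to 18.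

Step 3. The iridium boryl species and the pinacolborane formed may hydroborate or isomerise the prenyl alkene, or peroxide may oxidise the electron-rich phenoxide further. The fallback sets out from 2 and comes back at phenol 7, with the borylation done before any alkene is present. The same borylation/oxidation on 2 goes through the aryl pinacolboronate F6 to 3,5-bis(methoxymethoxy)phenol F7. Silylation (i-Pr3SiCl, imidazole, DMF) gives the triisopropylsilyl ether F8. n-BuLi in THF at 0 °C should lithiate between the two MOM ethers, the bulky silyl ether shielding its own ortho positions, to give the aryllithium F9. Copper-catalysed coupling with prenyl bromide 3 gives the prenylated silyl ether F10, and Bu4NF in THF at 0 °C releases 7.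

**Further compounds**

F1 | step 9 | racemic 4-[diethoxy(methyl)silyloxy]-5,7-bis(methoxymethoxy)-2-[3,4-bis(methoxymethoxy)-5-(3-methylbut-2-en-1-yl)phenyl]-6-(3-methylbut-2-en-1-yl)-2H-chromene | CCO[Si](C)(OCC)OC1=CC(c2cc(OCOC)c(OCOC)c(CC=C(C)C)c2)Oc2cc(OCOC)c(CC=C(C)C)c(OCOC)c12
F2 | step 9 | racemic 5,7-bis(methoxymethoxy)-2-[3,4-bis(methoxymethoxy)-5-(3-methylbut-2-en-1-yl)phenyl]-6-(3-methylbut-2-en-1-yl)-2,3-dihydro-4H-chromen-4-one | O=C1CC(c2cc(OCOC)c(OCOC)c(CC=C(C)C)c2)Oc2cc(OCOC)c(CC=C(C)C)c(OCOC)c12
F3 | step 9 | (2R,4R)-5,7-bis(methoxymethoxy)-2-[3,4-bis(methoxymethoxy)-5-(3-methylbut-2-en-1-yl)phenyl]-6-(3-methylbut-2-en-1-yl)chroman-4-ol | O[C@@H]1C[C@H](c2cc(OCOC)c(OCOC)c(CC=C(C)C)c2)Oc2cc(OCOC)c(CC=C(C)C)c(OCOC)c12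
F4 | step 8 | 6-hydroxy-2,4-bis(methoxymethoxy)-3-(3-methylbut-2-en-1-yl)benzaldehyde | O=Cc1c(O)cc(OCOC)c(CC=C(C)C)c1OCOC
F5 | step 8 | racemic 1-[6-hydroxy-2,4-bis(methoxymethoxy)-3-(3-methylbut-2-en-1-yl)phenyl]-3-[3,4-bis(methoxymethoxy)-5-(3-methylbut-2-en-1-yl)phenyl]prop-2-yn-1-ol | OC(C#Cc1cc(OCOC)c(OCOC)c(CC=C(C)C)c1)c1c(O)cc(OCOC)c(CC=C(C)C)c1OCOC
F6 | step 3 | 2-[3,5-bis(methoxymethoxy)phenyl]-4,4,5,5-tetramethyl-1,3,2-dioxaborolane | COCOc1cc(OCOC)cc(B2OC(C)(C)C(C)(C)O2)c1
F7 | step 3 | 3,5-bis(methoxymethoxy)phenol | COCOc1cc(O)cc(OCOC)c1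
F8 | step 3 | [3,5-bis(methoxymethoxy)phenoxy]triisopropylsilane | COCOc1cc(OCOC)cc(O[Si](C(C)C)(C(C)C)C(C)C)c1
F9 | step 3 | 2,6-bis(methoxymethoxy)-4-(triisopropylsilyloxy)phenyllithium | [Li]c1c(OCOC)cc(O[Si](C(C)C)(C(C)C)C(C)C)cc1OCOC
F10 | step 3 | [3,5-bis(methoxymethoxy)-4-(3-methylbut-2-en-1-yl)phenoxy]triisopropylsilane | COCOc1cc(O[Si](C(C)C)(C(C)C)C(C)C)cc(OCOC)c1CC=C(C)C
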